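**Strategy.** Everything rests on cutting the C4–C4a bond of the tetralin. The methine C4 carries two aryl groups and sits on C2' of the naphthalene ring, next to the free C1' hydroxyl; a carbinol at C4 can therefore lose water to an o-naphthoquinone methide, which the anisole ring captures through C4a. In one operation this forms the C4–C4a bond, closes the carbocycle C1–C2–C3–C4–C4a–C8a and sets C4 under a chiral Brønsted acid. The precursor is an open-chain 1,4-diarylbutane-1,4-diol derivative: C1 already (S) and masked as a TIPS ether, C4 a free carbinol (either epimer) beside the unprotected naphthol, and a bromine on the future C8 to block closure para to the methoxy group.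

Key step: step 7

Remarks.
- Target: (1S,4R)-4-(1-hydroxy-8-methoxynaphthalen-2-yl)-5-methoxy-1,2,3,4-tetrahydronaphthalen-1-ol; the C1 hydroxyl and the C4 naphthyl group are trans.
- Tetralin locants of the target are used for the open-chain compounds too; primed locants refer to the naphthalene.
- Assumption: the (S) acid in step 1 and the (R) acid in step 7 are taken as the correct antipodes. The first follows allylborations of benzaldehydes, where the R acid gives R alcohols; the second is taken as the antipode matched to C1. If either sense proves opposite, the mirror-image catalyst is used.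
- Design point: the naphthol is never protected. An acetal on the naphthol oxygen would have to be removed with acid beside the ionisable C4 carbinol, which would start the ring closure without control. The C2'-lithiated naphtholate is used instead.

**Route**

Step 1
Reactants: 1 2-bromo-5-methoxybenzaldehyde; 2 allylboronic acid pinacol ester
Product: 4 (S)-1-(2-bromo-5-methoxyphenyl)but-3-en-1-ol, via pinacol borate ester 3 (not isolated)
Conditions: (S)-TRIP phosphoric acid (5 mol%), PhMe, −30 °C; aq. NaHCO3
Reagents that add atoms: none
Why: Chiral phosphoric acid-catalysed allylboration of an aryl aldehyde through a chair transition state in which the acid bridges a boronate oxygen and the formyl hydrogen; the (S) acid should deliver the allyl group to the face that makes C1 (S), and hydrolysis of the borate on work-up frees the alcohol.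

Step 2
Reactants: 4 (S)-1-(2-bromo-5-methoxyphenyl)but-3-en-1-ol
Product: 5 (S)-1-(2-bromo-5-methoxyphenyl)but-3-en-1-yl triisopropylsilyl ether
Conditions: TIPSOTf, 2,6-lutidine, CH2Cl2, 0 °C
Reagents that add atoms: triisopropylsilyl trifluoromethanesulfonate, CC(C)[Si](C(C)C)(C(C)C)OS(=O)(=O)C(F)(F)F
Why: Silylation of a hindered secondary benzylic alcohol with a silyl triflate and a hindered pyridine base is standard and does not touch the stereocentre.

Step 3
Reactants: 5 (S)-1-(2-bromo-5-methoxyphenyl)but-3-en-1-yl triisopropylsilyl ether
Product: 7 (4S)-4-(2-bromo-5-methoxyphenyl)-4-(triisopropylsilyloxy)butan-1-ol, via B-alkyl-9-BBN adduct 6 (not isolated)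
Conditions: 9-BBN, THF, 0 °C → rt; then NaOH, H2O2, 0 °C
Reagents that add atoms: hydrogen peroxide, OO
Why: Hydroboration–oxidation; the bulky borane adds to the terminal carbon of the monosubstituted alkene and alkaline peroxide converts the C–B bond into C–OH, while the aryl bromide and the silyl ether are inert.

Step 4
Reactants: 7 (4S)-4-(2-bromo-5-methoxyphenyl)-4-(triisopropylsilyloxy)butan-1-ol
Product: 8 (4S)-4-(2-bromo-5-methoxyphenyl)-4-(triisopropylsilyloxy)butanal
Conditions: Dess–Martin periodinane, CH2Cl2, 0 °C → rt
Reagents that add atoms: none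
Why: Dess–Martin oxidation stops cleanly at the aldehyde, and there is no α-stereocentre to lose.

Step 5
Reactants: 9 8-methoxynaphthalen-1-ol
Product: 10 2-bromo-8-methoxynaphthalen-1-ol
Conditions: NBS (1.0 equiv), i-Pr2NH (0.1 equiv), CH2Cl2, 0 °C
Reagents that add atoms: N-bromosuccinimide, O=C1CCC(=O)N1Br
Why: Amine-catalysed ortho-selective bromination of a phenol, in which the N-bromoamine is delivered within a hydrogen-bonded phenol–amine pair, should place bromine on C2' in preference to the para carbon C4'.

Step 6
Reactants: 10 2-bromo-8-methoxynaphthalen-1-ol; 8 (4S)-4-(2-bromo-5-methoxyphenyl)-4-(triisopropylsilyloxy)butanal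
Product: 12 2-[(4S)-4-(2-bromo-5-methoxyphenyl)-1-hydroxy-4-(triisopropylsilyloxy)butyl]-8-methoxynaphthalen-1-ol (both epimers at the new carbinol carbon), via dilithiated naphtholate 11 (not isolated)
Conditions: 10 (1.3 equiv), n-BuLi (2.55 equiv), Et2O, −78 → 0 °C; then 8, THF, −78 °C; pH 7 buffer
Reagents that add atoms: none
Why: O-deprotonation followed by bromine–lithium exchange gives the C2'-lithiated lithium naphtholate, whose 1,2-addition to the aldehyde is far faster than exchange with the aryl bromide of 8; the new carbinol centre needs no control because both epimers converge in step 7.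

Step 7
Reactants: 12 2-[(4S)-4-(2-bromo-5-methoxyphenyl)-1-hydroxy-4-(triisopropylsilyloxy)butyl]-8-methoxynaphthalen-1-ol
Product: 14 (1S,4R)-8-bromo-4-(1-hydroxy-8-methoxynaphthalen-2-yl)-5-methoxy-1-(triisopropylsilyloxy)-1,2,3,4-tetrahydronaphthalene, via o-naphthoquinone methide 13 (not isolated)
Conditions: (R)-TRIP-derived N-triflyl phosphoramide (10 mol%), 5 Å MS, PhMe (0.005 M), 0 °C → rt
Reagents that add atoms: none
Why: The strong chiral acid protonates the C4 hydroxyl of either epimer, and loss of water gives the (E)-o-naphthoquinone methide 13, whose carbonyl oxygen stays hydrogen-bonded or ion-paired to the chiral anion; the anisole carbon flanked by the methoxy group and the tether (the future C4a) then adds to the exocyclic C4, and proton loss restores both aromatic systems. The closest known reaction type is the chiral Brønsted acid-catalysed Friedel–Crafts alkylation of arenes by in situ o-quinone methides, run here intramolecularly as the cyclialkylation of a 1,4-diarylbutanol to a 1-aryltetralin, with a stronger N-triflyl phosphoramide because a bromoanisole is a weak nucleophile. The six-membered ring closes 6-exo-trig with respect to the exocyclic C4=C2' bond. The new C4 centre is set by the chiral anion, which shields one face of the planar methide, and is reinforced by the C1 (S) centre: peri strain with the C8 bromine holds the silyloxy group pseudoaxial and peri strain with the C5 methoxy favours a pseudoaxial naphthyl, an arrangement that only the trans (1S,4R) isomer allows. Regioselectivity is needed because the carbon para to the methoxy group is intrinsically the better nucleophile, and the bromine on that carbon leaves only the ortho carbon free; the bulky silyl ether guards against oxygen trapping to a tetrahydrofuran, and C1 does not ionise because its ring offers only a meta methoxy and an ortho bromine. High dilution and sieves should suppress dimerisation of 13 with its vinylnaphthol tautomer, which in any case returns to 13 by protonation.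

Step 8
Reactants: 14 (1S,4R)-8-bromo-4-(1-hydroxy-8-methoxynaphthalen-2-yl)-5-methoxy-1-(triisopropylsilyloxy)-1,2,3,4-tetrahydronaphthalene
Product: 15 (1S,4R)-4-(1-hydroxy-8-methoxynaphthalen-2-yl)-5-methoxy-1-(triisopropylsilyloxy)-1,2,3,4-tetrahydronaphthalene
Conditions: H2 (1 atm), 10% Pd/C, Et3N, EtOAc–EtOH, rt
Reagents that add atoms: none
Why: Palladium-catalysed hydrogenolysis of an aryl bromide in the presence of an amine base is fast and should leave the benzylic silyl ether, the naphthalene ring and both stereocentres untouched.

Step 9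
Reactants: 15 (1S,4R)-4-(1-hydroxy-8-methoxynaphthalen-2-yl)-5-methoxy-1-(triisopropylsilyloxy)-1,2,3,4-tetrahydronaphthalene
Product: 16 (1S,4R)-4-(1-hydroxy-8-methoxynaphthalen-2-yl)-5-methoxy-1,2,3,4-tetrahydronaphthalen-1-ol
Conditions: TBAF, THF (degassed), 0 °C → rt; pH 7 buffer
Reagents that add atoms: none
Why: Fluoride cleavage of the silyl ether, driven by Si–F bond formation, runs under basic, non-ionising conditions, so the configurations at C1 and C4 are retained.

**Compound list**

1 | 2-bromo-5-methoxybenzaldehyde | COc1ccc(Br)c(C=O)c1 | starting material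
2 | allylboronic acid pinacol ester | C=CCB1OC(C)(C)C(C)(C)O1 | starting material
3 | 2-{[(1S)-1-(2-bromo-5-methoxyphenyl)but-3-en-1-yl]oxy}-4,4,5,5-tetramethyl-1,3,2-dioxaborolane | COc1ccc(Br)c(c1)[C@@H](OB1OC(C)(C)C(C)(C)O1)CC=C | intermediate (not isolated)
4 | (S)-1-(2-bromo-5-methoxyphenyl)but-3-en-1-ol | COc1ccc(Br)c(c1)[C@@H](O)CC=C | intermediate
5 | (S)-1-(2-bromo-5-methoxyphenyl)but-3-en-1-yl triisopropylsilyl ether | COc1ccc(Br)c(c1)[C@@H](O[Si](C(C)C)(C(C)C)C(C)C)CC=C | intermediate
6 | 9-[(4S)-4-(2-bromo-5-methoxyphenyl)-4-(triisopropylsilyloxy)butyl]-9-borabicyclo[3.3.1]nonane | COc1ccc(Br)c(c1)[C@@H](O[Si](C(C)C)(C(C)C)C(C)C)CCCB1C2CCCC1CCC2 | intermediate (not isolated)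
7 | (4S)-4-(2-bromo-5-methoxyphenyl)-4-(triisopropylsilyloxy)butan-1-ol | COc1ccc(Br)c(c1)[C@@H](O[Si](C(C)C)(C(C)C)C(C)C)CCCO | intermediate
8 | (4S)-4-(2-bromo-5-methoxyphenyl)-4-(triisopropylsilyloxy)butanal | COc1ccc(Br)c(c1)[C@@H](O[Si](C(C)C)(C(C)C)C(C)C)CCC=O | intermediate
9 | 8-methoxynaphthalen-1-ol | COc1cccc2cccc(O)c12 | starting material
10 | 2-bromo-8-methoxynaphthalen-1-ol | COc1cccc2ccc(Br)c(O)c12 | intermediate
11 | lithium 2-lithio-8-methoxynaphthalen-1-olate | COc1cccc2ccc([Li])c(O[Li])c12 | intermediate (not isolated)
12 | 2-[(4S)-4-(2-bromo-5-methoxyphenyl)-1-hydroxy-4-(triisopropylsilyloxy)butyl]-8-methoxynaphthalen-1-ol, both epimers at the carbinol carbon (precursor of the key step) | COc1ccc(Br)c(c1)[C@@H](O[Si](C(C)C)(C(C)C)C(C)C)CCC(O)c1ccc2cccc(OC)c2c1O | intermediate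
13 | (2E)-2-[(4S)-4-(2-bromo-5-methoxyphenyl)-4-(triisopropylsilyloxy)butylidene]-8-methoxynaphthalen-1(2H)-one | COc1ccc(Br)c(c1)[C@@H](O[Si](C(C)C)(C(C)C)C(C)C)CC/C=C1\C=Cc2cccc(OC)c2C1=O | intermediate (not isolated)
14 | (1S,4R)-8-bromo-4-(1-hydroxy-8-methoxynaphthalen-2-yl)-5-methoxy-1-(triisopropylsilyloxy)-1,2,3,4-tetrahydronaphthalene (product of the key step) | COc1ccc(Br)c2c1[C@@H](c1ccc3cccc(OC)c3c1O)CC[C@@H]2O[Si](C(C)C)(C(C)C)C(C)C | intermediate
15 | (1S,4R)-4-(1-hydroxy-8-methoxynaphthalen-2-yl)-5-methoxy-1-(triisopropylsilyloxy)-1,2,3,4-tetrahydronaphthalene | COc1cccc2c1[C@@H](c1ccc3cccc(OC)c3c1O)CC[C@@H]2O[Si](C(C)C)(C(C)C)C(C)C | intermediate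
16 | (1S,4R)-4-(1-hydroxy-8-methoxynaphthalen-2-yl)-5-methoxy-1,2,3,4-tetrahydronaphthalen-1-ol | COc1cccc2c1[C@@H](c1ccc3cccc(OC)c3c1O)CC[C@@H]2O | target

**Step count**

Total: 9 steps. Longest linear sequence: 8 steps (1, 2, 3, 4, 6, 7, 8, 9); step 5 is a one-step side branch.

**Steps most likely to fail**

1. Step 7 (key step). Capture of the quinone methide by the crowded, bromine-deactivated anisole carbon may be slow. Dimerisation of 13 with its vinylnaphthol tautomer, attack by the silyl ether oxygen (tetrahydrofuran formation with loss of silicon) or ipso attack at the bromine-bearing carbon could then take over. The facial preference of the acid may also oppose that of the C1 centre and erode the selectivity at C4. The fallback replaces the quinone methide and the chiral acid by a substrate-controlled closure through a benzyl-protected benzylic cation. It sets out from 10 and 8. Compound 10 is O-benzylated (BnBr, K2CO3, DMF) to 1-(benzyloxy)-2-bromo-8-methoxynaphthalene F1. Bromine–lithium exchange (n-BuLi, THF, −78 °C) gives [1-(benzyloxy)-8-methoxynaphthalen-2-yl]lithium F2, which adds to aldehyde 8 to give (4S)-1-[1-(benzyloxy)-8-methoxynaphthalen-2-yl]-4-(2-bromo-5-methoxyphenyl)-4-(triisopropylsilyloxy)butan-1-ol F3 as both C1 epimers. A catalytic achiral Lewis acid (Bi(OTf)3, CH2Cl2, −20 °C) ionises this carbinol to the cation stabilised by the ortho benzyloxy group. The classical cyclialkylation should then give (1S,4R)-4-[1-(benzyloxy)-8-methoxynaphthalen-2-yl]-8-bromo-5-methoxy-1-(triisopropylsilyloxy)-1,2,3,4-tetrahydronaphthalene F4, the trans isomer being favoured by the same two peri interactions. Hydrogenolysis (H2, Pd/C, NaOAc, EtOAc–EtOH) removes the benzyl ether and the bromine together and returns to the route at 15.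

2. Step 5. Bromination may occur at C4' (para to the hydroxyl) or on the methoxy-bearing ring, or twice, if the hydrogen bond from the hydroxyl to the peri methoxy group weakens the ortho delivery by the amine. The fallback uses directed ortho-metalation in place of electrophilic substitution and sets out from 9. Compound 9 is converted into 1-methoxy-8-(methoxymethoxy)naphthalene F5 (MOMCl, i-Pr2NEt, CH2Cl2). n-BuLi/TMEDA in Et2O at 0 °C should lithiate next to the better directing acetal oxygen and give [8-methoxy-1-(methoxymethoxy)naphthalen-2-yl]lithium F6. This is brominated with 1,2-dibromotetrachloroethane to 2-bromo-8-methoxy-1-(methoxymethoxy)naphthalene F7. HCl in MeOH then removes the acetal, which is harmless at this stage, and the route is rejoined at 10.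

3. Step 6. Exchange on the electron-rich lithium naphtholate may be incomplete, the aryllithium may exchange with the aryl bromide of 8, or the aldehyde may be enolised. The fallback is a boron-templated ortho-hydroxyalkylation of the free naphthol that needs no organolithium; it sets out from 9 and 8 and also bypasses step 5. Compound 9, aldehyde 8 and phenylboronic acid are heated in toluene with catalytic propanoic acid and removal of water. The aryl boronate formed on the naphthol oxygen delivers the aldehyde to C2' only and gives the cyclic phenylboronate of 12 (a 2-phenyl-4H-naphtho-1,3,2-dioxaborin, boron bridging the naphthol oxygen and the C4 carbinol oxygen) F8. Exchange with propane-1,3-diol releases the diol and returns to the route at 12.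

**Further compounds**

F1 | step 7 | 1-(benzyloxy)-2-bromo-8-methoxynaphthalene | COc1cccc2ccc(Br)c(OCc3ccccc3)c12
F2 | step 7 | [1-(benzyloxy)-8-methoxynaphthalen-2-yl]lithium | COc1cccc2ccc([Li])c(OCc3ccccc3)c12
F3 | step 7 | (4S)-1-[1-(benzyloxy)-8-methoxynaphthalen-2-yl]-4-(2-bromo-5-methoxyphenyl)-4-(triisopropylsilyloxy)butan-1-ol | COc1ccc(Br)c(c1)[C@@H](O[Si](C(C)C)(C(C)C)C(C)C)CCC(O)c1ccc2cccc(OC)c2c1OCc1ccccc1
F4 | step 7 | (1S,4R)-4-[1-(benzyloxy)-8-methoxynaphthalen-2-yl]-8-bromo-5-methoxy-1-(triisopropylsilyloxy)-1,2,3,4-tetrahydronaphthalene | COc1ccc(Br)c2c1[C@@H](c1ccc3cccc(OC)c3c1OCc1ccccc1)CC[C@@H]2O[Si](C(C)C)(C(C)C)C(C)C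
F5 | step 5 | 1-methoxy-8-(methoxymethoxy)naphthalene | COCOc1cccc2cccc(OC)c12
F6 | step 5 | [8-methoxy-1-(methoxymethoxy)naphthalen-2-yl]lithium | COCOc1c([Li])ccc2cccc(OC)c12
F7 | step 5 | 2-bromo-8-methoxy-1-(methoxymethoxy)naphthalene | COCOc1c(Br)ccc2cccc(OC)c12
F8 | step 6 | cyclic phenylboronate of 12 (2-phenyl-4H-naphtho-1,3,2-dioxaborin bearing the (3S)-3-(2-bromo-5-methoxyphenyl)-3-(triisopropylsilyloxy)propyl chain at C4) | COc1ccc(Br)c(c1)[C@@H](O[Si](C(C)C)(C(C)C)C(C)C)CCC1OB(c2ccccc2)Oc2c1ccc1cccc(OC)c21
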